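**Retrosynthetic overview** (labdane numbering: ring A = C1–C5/C10, ring B = C5–C10, side chain C11–C16 on C9, C17 = methyl on C8)

1. End game: the C15 alcohol comes from an N-methoxy-N-methyl enamide, the cis-7β-OAc/8β-OH pair from a Woodward cis-hydroxylation of a labda-7,13-diene on the hindered β face, C17 from the enol triflate of an 8-ketone, and C14–C15 from a Horner–Wadsworth–Emmons olefination of a C13 methyl ketone.
2. Key disconnection: ring B is opened at C8–C9 (and C11–C12); the 1,5-diketone 16 (C8=O, C13=O) is the product of an intramolecular de Mayo reaction of the monocyclic β-diketone 14, whose vinyl group on C10 is C9=C11.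
3. Enabling feature: the oxygenated ring B carbon C8 and the side-chain alkene carbon C13 are 1,5-related through C9, C11 and C12, so C8 and C13 can be the two carbonyls of an enolised 1,3-diketone into which the C9=C11 alkene is spliced.
4. 14 comes from methyl ketone 13 by Claisen condensation; 13 comes from ring A ketone 10, whose two stereocentres (C5, C10) are set in one Cu(OTf)2-catalysed asymmetric conjugate addition/enolate vinylation sequence on 2,4,4-trimethylcyclohex-2-enone; the C1 carbonyl is removed by Wolff–Kishner reduction.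
5. Ring order: ring A is bought; ring B is closed photochemically in step 7 through a transient cyclobutane; no other ring is made.

Key step: step 7

Remark 1: the sense of induction of the chiral Cu(OTf)2/NHC catalyst on enone 5 is not known in advance; the ligand enantiomer that gives the 3S configuration of 8 (C5) is taken.
Remark 2: 14 is written as the diketo tautomer; it reacts as the hydrogen-bonded enol.

**Step 1**
Reactants: 1 benzeneselenenyl chloride; 2 ethyl vinyl ether
Product: 4 2-(phenylselanyl)acetaldehyde, via α-chloro ether 3 (not isolated)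
Conditions: CH2Cl2, −78 °C; then H2O, NaHCO3, rt
Reagents that add atoms: water (O)
Why: Electrophilic selenenylation of an enol ether (selenium to the terminal carbon) followed by hydrolysis of the α-chloro ether should give the α-seleno aldehyde; no stereocentre is formed.

**Step 2**
Reactants: 5 2,4,4-trimethylcyclohex-2-en-1-one; 6 2-(2-bromoethyl)-2-methyl-1,3-dioxolane; 4 2-(phenylselanyl)acetaldehyde
Product: 9 (2S,3S)-2-[1-hydroxy-2-(phenylselanyl)ethyl]-2,4,4-trimethyl-3-[2-(2-methyl-1,3-dioxolan-2-yl)ethyl]cyclohexan-1-one (both carbinol epimers), via Grignard reagent 7 (not isolated), via bromomagnesium enolate 8 (not isolated)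
Conditions: 6, Mg, THF, 35 °C; then 5, Cu(OTf)2 (3 mol%), chiral imidazolinium NHC precursor (4 mol%), Et2O, −30 °C; then 4, −78 °C; aq NH4Cl
Reagents that add atoms: none
Why: Cu(OTf)2/NHC-catalysed asymmetric conjugate addition of a Grignard reagent to an α-methyl cyclic enone sets C5 under catalyst control, and the tetrasubstituted enolate 8 then undergoes an aldol addition to 4 on the face anti to the new C5 side chain, which sets the quaternary C10 (side chain and new C9 trans); the carbinol centre is left uncontrolled because step 3 destroys it.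

**Step 3**
Reactants: 9 (2S,3S)-2-[1-hydroxy-2-(phenylselanyl)ethyl]-2,4,4-trimethyl-3-[2-(2-methyl-1,3-dioxolan-2-yl)ethyl]cyclohexan-1-one
Product: 10 (2R,3S)-2-ethenyl-2,4,4-trimethyl-3-[2-(2-methyl-1,3-dioxolan-2-yl)ethyl]cyclohexan-1-one
Conditions: MsCl, Et3N, CH2Cl2, 0 °C to rt
Reagents that add atoms: none
Why: Mesylation of the β-hydroxy selenide triggers anti elimination through a seleniranium ion (β-hydroxy selenide elimination), which can only give the terminal vinyl group because C10 is quaternary; no stereocentre is touched.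

**Step 4**
Reactants: 10 (2R,3S)-2-ethenyl-2,4,4-trimethyl-3-[2-(2-methyl-1,3-dioxolan-2-yl)ethyl]cyclohexan-1-one
Product: 12 2-{2-[(1S,2R)-2-ethenyl-2,6,6-trimethylcyclohexyl]ethyl}-2-methyl-1,3-dioxolane, via hydrazone 11 (not isolated)
Conditions: N2H4·H2O, KOH, diethylene glycol, N2, 130 °C then 200 °C
Reagents that add atoms: none
Why: Wolff–Kishner reduction removes the C1 carbonyl through the hydrazone; the quaternary C10 cannot epimerise, the vinyl group cannot move into conjugation and the dioxolane is stable to base.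

**Step 5**
Reactants: 12 2-{2-[(1S,2R)-2-ethenyl-2,6,6-trimethylcyclohexyl]ethyl}-2-methyl-1,3-dioxolane
Product: 13 4-[(1S,2R)-2-ethenyl-2,6,6-trimethylcyclohexyl]butan-2-one
Conditions: 1 M HCl, THF, rt
Reagents that add atoms: water (O)
Why: Acid-catalysed acetal hydrolysis frees the C8 methyl ketone under conditions that leave the isolated vinyl group and both stereocentres alone.

**Step 6**
Reactants: 13 4-[(1S,2R)-2-ethenyl-2,6,6-trimethylcyclohexyl]butan-2-one
Product: 14 6-[(1S,2R)-2-ethenyl-2,6,6-trimethylcyclohexyl]hexane-2,4-dione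
Conditions: NaH, EtOAc, THF, reflux; then aq HCl
Reagents that add atoms: ethyl acetate (CCOC(C)=O)
Why: Crossed Claisen condensation of the methyl ketone with ethyl acetate acylates the less hindered methyl carbon (C12) and is driven by formation of the stabilised diketonate; the stereocentres are not involved.

**Step 7**
Reactants: 14 6-[(1S,2R)-2-ethenyl-2,6,6-trimethylcyclohexyl]hexane-2,4-dione
Product: 16 4-[(1R,4aS,8aS)-5,5,8a-trimethyl-2-oxodecahydronaphthalen-1-yl]butan-2-one, via cyclobutanol 15 (not isolated)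
Conditions: hν (300 nm), degassed cyclohexane (0.005 M), rt; then silica gel
Reagents that add atoms: none
Why: Excitation of the hydrogen-bonded enol C8(OH)=C12–C13=O of 14 gives an enone-like triplet whose C8 terminus adds to C9 of the vinyl group, the resulting C11/C12 1,4-biradical collapses to cyclobutanol 15, and the strained β-hydroxy ketone then undergoes retro-aldol cleavage of C8–C12 to the 1,5-diketone 16. The closest known reaction type is the de Mayo reaction (enol–alkene [2+2] photocycloaddition followed by retro-aldol opening) in its intramolecular form. Ring B closes in a 6-exo mode (C8 onto C9, four-atom tether C7–C6–C5–C10), while the cyclobutane closes by radical recombination C11–C12 and is opened again in the same flask. The only stereocentre that survives, C9, is set in the C8–C9 bond formation by a chair-like transition state in which both ring A substituents are equatorial and C11 is pseudo-equatorial, and because C9 ends up α to the new C8 ketone the same epimer (equatorial side chain, 9α-H) is also the thermodynamic one. The step needs straight (C8–C9/C11–C12) and not crossed (C8–C11/C9–C12) regiochemistry, which the tether length (six- against seven-membered first ring) and the trans arrangement of the two arms on ring A should secure, and it needs reaction through the C8=C12 enol, the only enol double bond that the tether lets reach the alkene. The configurations at C8 and C12 in 15 do not matter because C8 becomes a carbonyl carbon and C12 a CH2 group on ring opening.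

**Step 8**
Reactants: 16 4-[(1R,4aS,8aS)-5,5,8a-trimethyl-2-oxodecahydronaphthalen-1-yl]butan-2-one
Product: 17 (2E)-N-methoxy-N,3-dimethyl-5-[(1R,4aS,8aS)-5,5,8a-trimethyl-2-oxodecahydronaphthalen-1-yl]pent-2-enamide
Conditions: (EtO)2P(O)CH2C(O)N(OMe)Me, NaH, THF, 0 °C to 50 °C
Reagents that add atoms: diethyl {2-[methoxy(methyl)amino]-2-oxoethyl}phosphonate (CCOP(=O)(CC(=O)N(C)OC)OCC)
Why: Horner–Wadsworth–Emmons olefination should occur at the unhindered C13 methyl ketone and not at the C8 ketone, which is flanked by the tertiary C9 next to the quaternary C10; the weakly basic stabilised phosphonate anion limits aldol side reactions and should favour the (E)-alkene (minor Z isomer to be removed by chromatography), and any C9 epimer can equilibrate to the equatorial side chain under these conditions.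

**Step 9**
Reactants: 17 (2E)-N-methoxy-N,3-dimethyl-5-[(1R,4aS,8aS)-5,5,8a-trimethyl-2-oxodecahydronaphthalen-1-yl]pent-2-enamide
Product: 19 (1R,4aS,8aS)-1-{(3E)-5-[methoxy(methyl)amino]-3-methyl-5-oxopent-3-en-1-yl}-5,5,8a-trimethyl-1,4,4a,5,6,7,8,8a-octahydronaphthalen-2-yl trifluoromethanesulfonate, via potassium enolate 18 (not isolated)
Conditions: KN(SiMe3)2, THF, −78 °C; then PhNTf2, −78 °C to 0 °C
Reagents that add atoms: N-phenylbis(trifluoromethanesulfonimide) (O=S(=O)(N(c1ccccc1)S(=O)(=O)C(F)(F)F)C(F)(F)F)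
Why: Kinetic deprotonation of the ketone with a bulky amide base should occur at the C7 methylene and not at the hindered C9 methine, and O-triflation of the enolate (enol triflate formation) fixes the C7=C8 double bond without touching C9.

**Step 10**
Reactants: 19 (1R,4aS,8aS)-1-{(3E)-5-[methoxy(methyl)amino]-3-methyl-5-oxopent-3-en-1-yl}-5,5,8a-trimethyl-1,4,4a,5,6,7,8,8a-octahydronaphthalen-2-yl trifluoromethanesulfonate
Product: 20 (2E)-N-methoxy-N,3-dimethyl-5-[(1S,4aS,8aS)-2,5,5,8a-tetramethyl-1,4,4a,5,6,7,8,8a-octahydronaphthalen-1-yl]pent-2-enamide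
Conditions: MeZnCl, Pd(PPh3)4 (5 mol%), THF, 50 °C
Reagents that add atoms: methylzinc chloride (C[Zn]Cl)
Why: Negishi cross-coupling of the enol triflate installs C17 with the double bond held at C7=C8; the N-methoxy-N-methylamide is inert to the organozinc reagent.

**Step 11**
Reactants: 20 (2E)-N-methoxy-N,3-dimethyl-5-[(1S,4aS,8aS)-2,5,5,8a-tetramethyl-1,4,4a,5,6,7,8,8a-octahydronaphthalen-1-yl]pent-2-enamide
Product: 23 (2S,3R,4R,4aS,8aS)-3-hydroxy-4-{(3E)-5-[methoxy(methyl)amino]-3-methyl-5-oxopent-3-en-1-yl}-3,4a,8,8-tetramethyldecahydronaphthalen-2-yl acetate, via iodo acetate 21 (not isolated), via acetoxonium ion 22 (not isolated)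
Conditions: I2, AgOAc, AcOH, rt; then H2O–AcOH, 60 °C
Reagents that add atoms: silver acetate (CC(=O)[O-].[Ag+]); water (O)
Why: In this Woodward cis-hydroxylation the iodonium ion forms on the open α face of the electron-rich C7=C8 alkene (the conjugated C13=C14 alkene is deactivated), acetate opens it trans-diaxially at the tertiary C8 from the β face, the 8β-acetate displaces the 7α-iodide with inversion to give the β-face acetoxonium ion 22, and hydrolysis should deliver the cis-7β,8β hydroxy acetate on the face that osmylation does not reach, with the acetyl group settling on the secondary equatorial oxygen under the equilibrating conditions.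

**Step 12**
Reactants: 23 (2S,3R,4R,4aS,8aS)-3-hydroxy-4-{(3E)-5-[methoxy(methyl)amino]-3-methyl-5-oxopent-3-en-1-yl}-3,4a,8,8-tetramethyldecahydronaphthalen-2-yl acetate
Product: 24 (2S,3R,4R,4aS,8aS)-3-hydroxy-3,4a,8,8-tetramethyl-4-[(3E)-3-methyl-5-oxopent-3-en-1-yl]decahydronaphthalen-2-yl acetate
Conditions: Cp2Zr(H)Cl (2.5 equiv), THF, rt
Reagents that add atoms: none
Why: Reduction of the tertiary amide with Cp2Zr(H)Cl (amide to aldehyde reduction) stops at the aldehyde and tolerates the acetate, which an aluminium hydride would cleave; the (E)-alkene and all stereocentres are untouched.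

**Step 13**
Reactants: 24 (2S,3R,4R,4aS,8aS)-3-hydroxy-3,4a,8,8-tetramethyl-4-[(3E)-3-methyl-5-oxopent-3-en-1-yl]decahydronaphthalen-2-yl acetate
Product: 25 (2S,3R,4R,4aS,8aS)-3-hydroxy-4-[(3E)-5-hydroxy-3-methylpent-3-en-1-yl]-3,4a,8,8-tetramethyldecahydronaphthalen-2-yl acetate
Conditions: NaBH4, CeCl3·7H2O, MeOH, 0 °C
Reagents that add atoms: none
Why: Luche reduction should give clean 1,2-reduction of the enal to the allylic alcohol without touching the acetate, the alkene geometry or any stereocentre.

**Compound list**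

1 | benzeneselenenyl chloride | Cl[Se]c1ccccc1 | starting material
2 | ethyl vinyl ether | C=COCC | starting material
3 | (2-chloro-2-ethoxyethyl)(phenyl)selane (not isolated) | CCOC(Cl)C[Se]c1ccccc1 | intermediate
4 | 2-(phenylselanyl)acetaldehyde | O=CC[Se]c1ccccc1 | intermediate
5 | 2,4,4-trimethylcyclohex-2-en-1-one | CC1=CC(C)(C)CCC1=O | starting material
6 | 2-(2-bromoethyl)-2-methyl-1,3-dioxolane | CC1(CCBr)OCCO1 | starting material
7 | [2-(2-methyl-1,3-dioxolan-2-yl)ethyl]magnesium bromide (not isolated) | CC1(CC[Mg]Br)OCCO1 | intermediate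
8 | bromomagnesium (3S)-2,4,4-trimethyl-3-[2-(2-methyl-1,3-dioxolan-2-yl)ethyl]cyclohex-1-en-1-olate (not isolated) | CC1(OCCO1)CC[C@H]2C(C)(C)CCC(O[Mg]Br)=C2C | intermediate
9 | (2S,3S)-2-[1-hydroxy-2-(phenylselanyl)ethyl]-2,4,4-trimethyl-3-[2-(2-methyl-1,3-dioxolan-2-yl)ethyl]cyclohexan-1-one (both carbinol epimers) | CC1(OCCO1)CC[C@H]2C(C)(C)CCC(=O)[C@]2(C)C(O)C[Se]c3ccccc3 | intermediate
10 | (2R,3S)-2-ethenyl-2,4,4-trimethyl-3-[2-(2-methyl-1,3-dioxolan-2-yl)ethyl]cyclohexan-1-one | CC1(OCCO1)CC[C@H]2C(C)(C)CCC(=O)[C@]2(C)C=C | intermediate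
11 | hydrazone of 10 (not isolated) | CC1(OCCO1)CC[C@H]2C(C)(C)CCC(=NN)[C@]2(C)C=C | intermediate
12 | 2-{2-[(1S,2R)-2-ethenyl-2,6,6-trimethylcyclohexyl]ethyl}-2-methyl-1,3-dioxolane | CC1(OCCO1)CC[C@H]2C(C)(C)CCC[C@]2(C)C=C | intermediate
13 | 4-[(1S,2R)-2-ethenyl-2,6,6-trimethylcyclohexyl]butan-2-one | CC(=O)CC[C@H]1C(C)(C)CCC[C@]1(C)C=C | intermediate
14 | 6-[(1S,2R)-2-ethenyl-2,6,6-trimethylcyclohexyl]hexane-2,4-dione (mainly enol) | CC(=O)CC(=O)CC[C@H]1C(C)(C)CCC[C@]1(C)C=C | intermediate
15 | cyclobutanol photoadduct: ring A/ring B/cyclobutane tricycle with C8–OH and acetyl on C12, C8 and C12 epimers (not isolated) | CC(=O)C1C[C@H]2C1(O)CC[C@H]3C(C)(C)CCC[C@@]32C | intermediate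
16 | 4-[(1R,4aS,8aS)-5,5,8a-trimethyl-2-oxodecahydronaphthalen-1-yl]butan-2-one | O=C1CC[C@H]2C(C)(C)CCC[C@]2(C)[C@H]1CCC(C)=O | intermediate
17 | (2E)-N-methoxy-N,3-dimethyl-5-[(1R,4aS,8aS)-5,5,8a-trimethyl-2-oxodecahydronaphthalen-1-yl]pent-2-enamide | O=C1CC[C@H]2C(C)(C)CCC[C@]2(C)[C@H]1CC/C(C)=C/C(=O)N(C)OC | intermediate
18 | potassium enolate of 17 at C7–C8 (not isolated) | [K+].[O-]C1=CC[C@H]2C(C)(C)CCC[C@]2(C)[C@H]1CC/C(C)=C/C(=O)N(C)OC | intermediate
19 | (1R,4aS,8aS)-1-{(3E)-5-[methoxy(methyl)amino]-3-methyl-5-oxopent-3-en-1-yl}-5,5,8a-trimethyl-1,4,4a,5,6,7,8,8a-octahydronaphthalen-2-yl trifluoromethanesulfonate | O=S(=O)(OC1=CC[C@H]2C(C)(C)CCC[C@]2(C)[C@H]1CC/C(C)=C/C(=O)N(C)OC)C(F)(F)F | intermediate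
20 | (2E)-N-methoxy-N,3-dimethyl-5-[(1S,4aS,8aS)-2,5,5,8a-tetramethyl-1,4,4a,5,6,7,8,8a-octahydronaphthalen-1-yl]pent-2-enamide | CC1=CC[C@H]2C(C)(C)CCC[C@]2(C)[C@H]1CC/C(C)=C/C(=O)N(C)OC | intermediate
21 | 7α-iodo-8β-acetoxy adduct of 20, trans-diaxial (not isolated) | I[C@@H]1C[C@H]2C(C)(C)CCC[C@]2(C)[C@@H](CC/C(C)=C/C(=O)N(C)OC)[C@@]1(C)OC(C)=O | intermediate
22 | 7β,8β-fused 2-methyl-1,3-dioxolan-2-ylium acetate (not isolated) | C[C+]1O[C@H]2C[C@H]3C(C)(C)CCC[C@]3(C)[C@@H](CC/C(C)=C/C(=O)N(C)OC)[C@@]2(C)O1.CC(=O)[O-] | intermediate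
23 | (2S,3R,4R,4aS,8aS)-3-hydroxy-4-{(3E)-5-[methoxy(methyl)amino]-3-methyl-5-oxopent-3-en-1-yl}-3,4a,8,8-tetramethyldecahydronaphthalen-2-yl acetate | CC(=O)O[C@H]1C[C@H]2C(C)(C)CCC[C@]2(C)[C@@H](CC/C(C)=C/C(=O)N(C)OC)[C@@]1(C)O | intermediate
24 | (2S,3R,4R,4aS,8aS)-3-hydroxy-3,4a,8,8-tetramethyl-4-[(3E)-3-methyl-5-oxopent-3-en-1-yl]decahydronaphthalen-2-yl acetate | CC(=O)O[C@H]1C[C@H]2C(C)(C)CCC[C@]2(C)[C@@H](CC/C(C)=C/C=O)[C@@]1(C)O | intermediate
25 | (2S,3R,4R,4aS,8aS)-3-hydroxy-4-[(3E)-5-hydroxy-3-methylpent-3-en-1-yl]-3,4a,8,8-tetramethyldecahydronaphthalen-2-yl acetate (7β-acetoxy, 8β-hydroxy, 8α-methyl, 9α-H, 5α-H, 10β-methyl) | CC(=O)O[C@H]1C[C@H]2C(C)(C)CCC[C@]2(C)[C@@H](CC/C(C)=C/CO)[C@@]1(C)O | target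

**Step count and risks**

Total step count: 13. Longest linear sequence: 13 steps (1 and 2 through 4, 9, 10, 12, 13, 14, 16, 17, 19, 20, 23, 24 to 25); counted from 5 or 6 it is 12.

Most likely to fail, first: step 7. The excited acyclic enol may lose its energy by rotation about the C8=C12 bond, the minor diketo tautomer may undergo Norrish type 2 cleavage through the C5 hydrogen, and some bonding of C8 to C11 (crossed mode) may compete with the 6-exo closure. The fallback sets out from 14 and comes back at 16. Treatment of 14 with BF3·OEt2 (CH2Cl2, rt) gives the difluoroboron β-diketonate F1, a rigid chromophore that cannot decay by enol rotation and has no diketo tautomer. Irradiation of F1 (300 nm, MeCN) closes ring B through the boron-bound cyclobutane adduct F2, which ring-opens and is hydrolysed to 16 on work-up with aqueous NaOAc.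

Second: step 2. Conversion and enantioselectivity of the conjugate addition may be poor because the β-carbon lies between an α-methyl group and a quaternary γ-carbon, and the hindered enolate may deprotonate the enolisable aldehyde 4 instead of adding to it. The fallback sets out from 7 and comes back at 9. Transmetalation of 7 with ZnCl2 (0.5 equiv, salts removed with 1,4-dioxane) gives bis[2-(2-methyl-1,3-dioxolan-2-yl)ethyl]zinc F3. Its Cu(OTf)2/chiral phosphoramidite-catalysed conjugate addition to commercial 4,4-dimethylcyclohex-2-en-1-one (CC1(C)CCC(=O)C=C1), an enone without α-substituent and the standard substrate class for this reaction, with in situ methylation (MeI, HMPA) gives (2R,3R)-2,4,4-trimethyl-3-[2-(2-methyl-1,3-dioxolan-2-yl)ethyl]cyclohexan-1-one F4 with C5 set. Thermodynamic silylation (Me3SiCl, NaI, Et3N, MeCN) gives the tetrasubstituted trimethylsilyl enol ether F5. Cleavage of F5 with MeLi (THF, 0 °C) and addition of 4 at −78 °C then delivers 9, the aldehyde again entering anti to the C5 side chain.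

Third: step 11. The tertiary C8 oxygen function may be lost by elimination from the iodo acetate or the hydroxy acetate in warm acetic acid, the acetyl group may stay in part on the tertiary oxygen, and some iodonium ion may form on the β face. The fallback sets out from 20 and comes back at 23. Epoxidation with mCPBA (CH2Cl2, NaHCO3, 0 °C) on the open α face gives the 7α,8α-epoxide F6. Acid-catalysed hydrolysis (HClO4, aq THF) opens it at the tertiary C8 with inversion to the trans-diaxial 7α,8β-diol F7. Dess–Martin oxidation of the secondary alcohol gives the 8β-hydroxy-7-ketone F8. NaBH4 (MeOH, 0 °C) delivers hydride axially from the α face to give the cis-7β,8β-diol F9, and Ac2O/pyridine acetylates only the secondary hydroxyl to give 23.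

**Further compounds**

F1 | step 7 | difluoroboron β-diketonate of 14 (2,2-difluoro-1,3,2-dioxaborinine chelate) | CC1=CC(CC[C@H]2C(C)(C)CCC[C@]2(C)C=C)=[O+][B-](F)(F)O1
F2 | step 7 | boron-bound cyclobutane photoadduct of F1 (C8–C9 and C11–C12 bonds formed, C8/C9/C12 epimers) | CC1=[O+][B-](F)(F)OC23CC[C@H]4C(C)(C)CCC[C@]4(C)C3CC12
F3 | step 2 | bis[2-(2-methyl-1,3-dioxolan-2-yl)ethyl]zinc | CC1(CC[Zn]CCC2(C)OCCO2)OCCO1
F4 | step 2 | (2R,3R)-2,4,4-trimethyl-3-[2-(2-methyl-1,3-dioxolan-2-yl)ethyl]cyclohexan-1-one | CC1(OCCO1)CC[C@H]2C(C)(C)CCC(=O)[C@@H]2C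
F5 | step 2 | trimethyl({(3S)-2,4,4-trimethyl-3-[2-(2-methyl-1,3-dioxolan-2-yl)ethyl]cyclohex-1-en-1-yl}oxy)silane | CC1(OCCO1)CC[C@H]2C(C)(C)CCC(O[Si](C)(C)C)=C2C
F6 | step 11 | 7α,8α-epoxide of 20 | O1[C@@H]2C[C@H]3C(C)(C)CCC[C@]3(C)[C@@H](CC/C(C)=C/C(=O)N(C)OC)[C@]12C
F7 | step 11 | 7α,8β-diol (trans-diaxial) | O[C@@H]1C[C@H]2C(C)(C)CCC[C@]2(C)[C@@H](CC/C(C)=C/C(=O)N(C)OC)[C@@]1(C)O
F8 | step 11 | 8β-hydroxy-8α-methyl-7-ketone | O=C1C[C@H]2C(C)(C)CCC[C@]2(C)[C@@H](CC/C(C)=C/C(=O)N(C)OC)[C@@]1(C)O
F9 | step 11 | 7β,8β-diol (cis) | O[C@H]1C[C@H]2C(C)(C)CCC[C@]2(C)[C@@H](CC/C(C)=C/C(=O)N(C)OC)[C@@]1(C)O
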